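The synthesis rests on disconnecting the cyclopentene ring of the tetrahydroindene at C1–C2 and C3a–C7a. In the forward sense, one rhodium-catalysed operation joins a (Z)-dienylboronate to (E)-pent-3-en-2-one: asymmetric conjugate alkenylation forms C1–C2, and the enolate so generated closes onto the boronate's own α,β-unsaturated ester to form C3a–C7a, setting C1, C7a and C3a. The step exploits two features: C3a lies β to the C4 carboxyl carbon, and C1/C7a are the β/α carbons of a methyl ketone whose carbonyl carbon becomes the methyl-bearing C7. The precursor is an acyclic δ-boryl dienoate carrying the C5 quaternary centre; the cyclohexene ring is closed afterwards by olefin metathesis.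

Key step: step 10

Remark: locants follow the 3a,4,5,7a-tetrahydro-1H-indene numbering of the target (C1 CHMe; C2=C3 with ethyl on C3; C3a; C4 with CO2H; C5 with the dienyl chain; C6=C7 with methyl on C7; C7a); CIP descriptors of untouched centres change in places only because substituent priorities change. Compounds 1, 5, 16 and 22 are taken as commercial.

Step 1
Reactants: 1 prop-2-yn-1-ol
Product: 3 (2Z)-2-ethyl-3-iodoprop-2-en-1-ol, via alkenylmagnesium alkoxide 2 (not isolated)
Conditions: EtMgBr (2.5 equiv), CuI (10 mol%), Et2O/THF, −10 °C to rt; then I2, −20 °C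
Reagents that add atoms: ethylmagnesium bromide CC[Mg]Br; iodine II
Why: copper-catalysed anti-carbomagnesiation of the propargylic alkoxide puts ethyl on C2 and magnesium on C3 cis to the chelating CH2O group, so iodinolysis with retention should give the (Z)-iodide.

Step 2
Reactants: 3 (2Z)-2-ethyl-3-iodoprop-2-en-1-ol
Product: 4 (2Z)-2-ethyl-3-iodoprop-2-enal
Conditions: MnO2 (excess), CH2Cl2, rt
Reagents that add atoms: none
Why: allylic alcohol oxidation on MnO2 should stop at the enal and leave the (Z)-iodoalkene untouched.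

Step 3
Reactants: 5 (2S)-but-3-yn-2-ol
Product: 6 (2S)-pent-3-yn-2-ol
Conditions: n-BuLi (2.1 equiv), THF, −78 °C; MeI (1.0 equiv), −78 °C to rt
Reagents that add atoms: iodomethane CI
Why: SN2 C-methylation of the alkynide carbon of the alkoxide–alkynide dianion, with the carbinol stereocentre untouched.

Step 4
Reactants: 6 (2S)-pent-3-yn-2-ol
Product: 8 (2S,3Z)-4-iodopent-3-en-2-ol, via cyclic alkenylaluminate 7 (not isolated)
Conditions: NaAlH2(OCH2CH2OMe)2 (1.5 equiv), THF, 0 °C to rt; then I2, −78 °C
Reagents that add atoms: iodine II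
Why: hydroxyl-directed trans-hydroalumination delivers hydride to C3 and aluminium to C4 inside a five-membered aluminate, so iodinolysis with retention should place iodine cis to the carbinol carbon.

Step 5
Reactants: 8 (2S,3Z)-4-iodopent-3-en-2-ol
Product: 9 (2S,3Z)-4-methylhept-3-en-5-yn-2-ol
Conditions: propyne (excess), PdCl2(PPh3)2 (3 mol%), CuI (5 mol%), Et3N, THF, 0 °C to rt
Reagents that add atoms: propyne CC#C
Why: Sonogashira coupling of the alkenyl iodide proceeds with retention of the (Z) geometry.

Step 6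
Reactants: 9 (2S,3Z)-4-methylhept-3-en-5-yn-2-ol
Product: 11 methyl (3R,4E)-3-methyl-3-(prop-1-yn-1-yl)hex-4-enoate, via mixed ketene acetal 10 (not isolated)
Conditions: MeC(OMe)3 (6 equiv), EtCO2H (10 mol%), toluene, 110 °C, removal of MeOH
Reagents that add atoms: trimethyl orthoacetate COC(C)(OC)OC
Why: Johnson–Claisen rearrangement through a chair transition state with the carbinol methyl equatorial transfers the (S) carbinol chirality of the (Z)-alkene to the new quaternary carbon (future C5) as (R) and gives the (E)-propenyl group.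

Step 7
Reactants: 11 methyl (3R,4E)-3-methyl-3-(prop-1-yn-1-yl)hex-4-enoate; 4 (2Z)-2-ethyl-3-iodoprop-2-enal
Product: 12 methyl (3S,4E)-2-[(2Z)-2-ethyl-1-hydroxy-3-iodoprop-2-en-1-yl]-3-methyl-3-(prop-1-yn-1-yl)hex-4-enoate (diastereomers at C2 and the carbinol carbon)
Conditions: LiN(iPr)2 (1.1 equiv), THF, −78 °C; then 4, −78 °C; aqueous work-up
Reagents that add atoms: none
Why: aldol 1,2-addition of the lithium ester enolate to the aldehyde, the two new stereocentres being inconsequential because both are erased in steps 8 and 10.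

Step 8
Reactants: 12 aldol adduct
Product: 14 methyl (2Z,3R,4E)-2-[(2Z)-2-ethyl-3-iodoprop-2-en-1-ylidene]-3-methyl-3-(prop-1-yn-1-yl)hex-4-enoate, via mesylate 13 (not isolated)
Conditions: MsCl, Et3N, CH2Cl2, 0 °C; then DBU, rt
Reagents that add atoms: none
Why: mesylation and E1cB elimination should give the conjugated dienoate, both aldol diastereomers converging on the (2Z) isomer in which the iodoalkenyl group avoids the quaternary carbon.

Step 9
Reactants: 14 iododienoate
Product: 15 methyl (2Z,3R,4E)-2-[(2Z)-2-ethyl-3-(4,4,5,5-tetramethyl-1,3,2-dioxaborolan-2-yl)prop-2-en-1-ylidene]-3-methyl-3-(prop-1-yn-1-yl)hex-4-enoate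
Conditions: B2pin2 (1.1 equiv), PdCl2(dppf) (3 mol%), KOPh (1.5 equiv), toluene, 50 °C
Reagents that add atoms: bis(pinacolato)diboron CC1(C)OB(OC1(C)C)B1OC(C)(C)C(C)(C)O1
Why: Miyaura borylation of the alkenyl iodide occurs with retention of the (Z) geometry, the weak phenoxide base suppressing Suzuki-type homocoupling.

Step 10
Reactants: 15 dienylboronate; 16 (3E)-pent-3-en-2-one
Product: 18 methyl (3S,4E)-2-[(1S,4R,5S)-5-acetyl-2-ethyl-4-methylcyclopent-2-en-1-yl]-3-methyl-3-(prop-1-yn-1-yl)hex-4-enoate (C2 epimers), via open-chain conjugate adduct 17 (not isolated)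
Conditions: 16 (3 equiv), [Rh(cod)Cl]2 (2.5 mol%), BINAP (5.5 mol%; enantiomer as required for 18), aq. KOH (30 mol%), 1,4-dioxane, 50 °C
Reagents that add atoms: none
Why: Proposed new method: boron-to-rhodium transfer from 15 gives a (Z)-dienylrhodium species that inserts enone 16 at its β-carbon (new C1–C2 bond), and the resulting oxa-π-allyl rhodium enolate 17 (or its potassium enolate after protonolysis) adds through its α-carbon to the β-carbon of the pendant α,β-unsaturated ester (new C3a–C7a bond) before the ester enolate is protonated; the closest known reaction types are the rhodium-catalysed asymmetric conjugate addition of alkenylboron reagents to acyclic enones (Hayashi–Miyaura reaction) and rhodium-catalysed conjugate addition/Michael cyclisation cascades of boron reagents that carry a pendant acceptor, neither of which has been shown for a δ-boryl dienoate delivering a cyclopentene. Only the cyclopentene ring closes here, in a 5-exo-trig Michael mode in which the (Z)-alkene of the boronate becomes the ring C2=C3 bond. C1 is set by the chiral ligand, which selects one enantioface of 16 (the BINAP enantiomer that furnishes (R) at this centre in 18 is the one used), whereas C7a, which stays epimerisable next to the acetyl group, and C3a are set relative to C1 by the ring closure, which should place the three ring substituents all-trans. The step needs 1,4-addition to 16 rather than to the dienoate of a second molecule of 15 or to the alkyne, which is secured by the excess of unhindered enone, by the α-branching of the dienoate and by the (2Z) geometry that holds the propynyl group away from the rhodium-bearing carbon. Adduct that is protonated before cyclising should still close under the basic medium, and the C2 epimers of the side chain converge in step 13.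

Step 11
Reactants: 18 cyclopentenyl methyl ketone
Product: 19 methyl (3S,4E)-2-[(1S,4R,5S)-2-ethyl-4-methyl-5-(prop-1-en-2-yl)cyclopent-2-en-1-yl]-3-methyl-3-(prop-1-yn-1-yl)hex-4-enoate (C2 epimers)
Conditions: Ph3PCH3Br (1.5 equiv), KOtBu (1.4 equiv), THF, 0 °C to rt
Reagents that add atoms: methyltriphenylphosphonium bromide C[P+](c1ccccc1)(c1ccccc1)c1ccccc1.[Br-]
Why: Wittig methylenation of the methyl ketone is chemoselective over the hindered ester, and the adjacent C7a centre, should it epimerise, returns to the all-trans arrangement.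

Step 12
Reactants: 19 isopropenyl/propenyl diene
Product: 20 methyl (1R,3aS,5S,7aS)-3-ethyl-1,5,7-trimethyl-5-(prop-1-yn-1-yl)-3a,4,5,7a-tetrahydro-1H-indene-4-carboxylate (C4 epimers)
Conditions: second-generation Hoveyda–Grubbs catalyst (5 mol%), toluene, 80 °C
Reagents that add atoms: none
Why: ring-closing metathesis between the isopropenyl and (E)-propenyl groups forms the C6=C7 bond and the trans-fused cyclohexene with loss of propene, the only other π-bonds being a trisubstituted ring alkene and a hindered internal alkyne.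

Step 13
Reactants: 20 bicyclic ester
Product: 21 methyl (1R,3aR,4R,5R,7aS)-3-ethyl-1,4,5,7-tetramethyl-5-(prop-1-yn-1-yl)-3a,4,5,7a-tetrahydro-1H-indene-4-carboxylate
Conditions: LiN(iPr)2 (1.3 equiv), THF, −78 °C; MeI, DMPU, −78 to 0 °C
Reagents that add atoms: iodomethane CI
Why: ester enolate alkylation in which iodomethane should enter axially at C4, anti to the pseudoaxial propynyl group on C5 of the conformationally locked trans-fused ring, setting the C4 quaternary centre with the ester equatorial whichever C4 epimer is used.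

Step 14
Reactants: 21 propynyl ester; 22 [(E)-2-bromoethenyl]benzene
Product: 24 methyl (1R,3aR,4R,5S,7aS)-3-ethyl-1,4,5,7-tetramethyl-5-[(1E,3E)-2-methyl-4-phenylbuta-1,3-dien-1-yl]-3a,4,5,7a-tetrahydro-1H-indene-4-carboxylate, via alkenylzirconocene chloride 23 (not isolated)
Conditions: Cp2Zr(H)Cl (2 equiv), THF, 40 °C; then 22, Pd(PPh3)4 (5 mol%), ZnCl2 (20 mol%), rt
Reagents that add atoms: none
Why: syn-hydrozirconation of the internal alkyne places zirconium on the methyl-bearing carbon remote from the quaternary centre, and Negishi-type alkenyl–alkenyl coupling with the (E)-bromide retains both geometries to give the (1E,3E)-diene.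

Step 15
Reactants: 24 methyl ester of the target
Product: 25 (1R,3aR,4R,5S,7aS)-3-ethyl-1,4,5,7-tetramethyl-5-[(1E,3E)-2-methyl-4-phenylbuta-1,3-dien-1-yl]-3a,4,5,7a-tetrahydro-1H-indene-4-carboxylic acid (Zyggomphic acid B)
Conditions: NaSEt (5 equiv), DMF, 90 °C; then 1 M HCl
Reagents that add atoms: none
Why: SN2 demethylation by thiolate at the ester methyl group cleaves the hindered ester without attack at its shielded carbonyl or at any stereocentre.

Compound list
1 | prop-2-yn-1-ol | C#CCO | starting material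
2 | bromomagnesium (2Z)-3-(bromomagnesio)-2-ethylprop-2-en-1-olate | CC/C(=C/[Mg]Br)CO[Mg]Br | intermediate
3 | (2Z)-2-ethyl-3-iodoprop-2-en-1-ol | CC/C(=C/I)CO | intermediate
4 | (2Z)-2-ethyl-3-iodoprop-2-enal | CC/C(=C/I)C=O | intermediate
5 | (2S)-but-3-yn-2-ol | C[C@H](O)C#C | starting material
6 | (2S)-pent-3-yn-2-ol | C[C@H](O)C#CC | intermediate
7 | sodium (5S)-2,2-bis(2-methoxyethoxy)-3,5-dimethyl-2,5-dihydro-1,2-oxaluminol-2-uide | C[C@@H]1O[Al-](OCCOC)(OCCOC)C(C)=C1.[Na+] | intermediate
8 | (2S,3Z)-4-iodopent-3-en-2-ol | C[C@H](O)/C=C(/C)I | intermediate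
9 | (2S,3Z)-4-methylhept-3-en-5-yn-2-ol | C[C@H](O)/C=C(/C)C#CC | intermediate
10 | (2S,3Z)-2-[(1-methoxyethenyl)oxy]-4-methylhept-3-en-5-yne | C=C(OC)O[C@@H](C)/C=C(/C)C#CC | intermediate
11 | methyl (3R,4E)-3-methyl-3-(prop-1-yn-1-yl)hex-4-enoate | COC(=O)C[C@@](C)(C#CC)/C=C/C | intermediate
12 | methyl (3S,4E)-2-[(2Z)-2-ethyl-1-hydroxy-3-iodoprop-2-en-1-yl]-3-methyl-3-(prop-1-yn-1-yl)hex-4-enoate, mixture at C2 and the carbinol carbon (C3 unchanged in space) | CC/C(=C/I)C(O)C(C(=O)OC)[C@@](C)(C#CC)/C=C/C | intermediate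
13 | methyl (3S,4E)-2-[(2Z)-2-ethyl-3-iodo-1-(methanesulfonyloxy)prop-2-en-1-yl]-3-methyl-3-(prop-1-yn-1-yl)hex-4-enoate | CC/C(=C/I)C(OS(C)(=O)=O)C(C(=O)OC)[C@@](C)(C#CC)/C=C/C | intermediate
14 | methyl (2Z,3R,4E)-2-[(2Z)-2-ethyl-3-iodoprop-2-en-1-ylidene]-3-methyl-3-(prop-1-yn-1-yl)hex-4-enoate | CC/C(=C/I)/C=C(\C(=O)OC)[C@@](C)(C#CC)/C=C/C | intermediate
15 | methyl (2Z,3R,4E)-2-[(2Z)-2-ethyl-3-(4,4,5,5-tetramethyl-1,3,2-dioxaborolan-2-yl)prop-2-en-1-ylidene]-3-methyl-3-(prop-1-yn-1-yl)hex-4-enoate | CC/C(=C/B1OC(C)(C)C(C)(C)O1)/C=C(\C(=O)OC)[C@@](C)(C#CC)/C=C/C | intermediate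
16 | (3E)-pent-3-en-2-one | C/C=C/C(C)=O | starting material
17 | methyl (2Z,3R,4E)-2-[(2Z,4S)-2-ethyl-4-methyl-6-oxohept-2-en-1-ylidene]-3-methyl-3-(prop-1-yn-1-yl)hex-4-enoate (shown as the ketone form of the enolate) | CC/C(=C/[C@@H](C)CC(C)=O)/C=C(\C(=O)OC)[C@@](C)(C#CC)/C=C/C | intermediate
18 | methyl (3S,4E)-2-[(1S,4R,5S)-5-acetyl-2-ethyl-4-methylcyclopent-2-en-1-yl]-3-methyl-3-(prop-1-yn-1-yl)hex-4-enoate, C2 epimers, ring substituents all-trans | CCC1=C[C@@H](C)[C@H](C(C)=O)[C@H]1C(C(=O)OC)[C@@](C)(C#CC)/C=C/C | intermediate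
19 | methyl (3S,4E)-2-[(1S,4R,5S)-2-ethyl-4-methyl-5-(prop-1-en-2-yl)cyclopent-2-en-1-yl]-3-methyl-3-(prop-1-yn-1-yl)hex-4-enoate, C2 epimers | CCC1=C[C@@H](C)[C@H](C(C)=C)[C@H]1C(C(=O)OC)[C@@](C)(C#CC)/C=C/C | intermediate
20 | methyl (1R,3aS,5S,7aS)-3-ethyl-1,5,7-trimethyl-5-(prop-1-yn-1-yl)-3a,4,5,7a-tetrahydro-1H-indene-4-carboxylate, C4 epimers, trans ring fusion | CCC1=C[C@@H](C)[C@@H]2C(C)=C[C@](C)(C#CC)C(C(=O)OC)[C@@H]12 | intermediate
21 | methyl (1R,3aR,4R,5R,7aS)-3-ethyl-1,4,5,7-tetramethyl-5-(prop-1-yn-1-yl)-3a,4,5,7a-tetrahydro-1H-indene-4-carboxylate | CCC1=C[C@@H](C)[C@@H]2C(C)=C[C@](C)(C#CC)[C@](C)(C(=O)OC)[C@@H]12 | intermediate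
22 | [(E)-2-bromoethenyl]benzene | Br/C=C/c1ccccc1 | starting material
23 | chlorobis(cyclopentadienyl)zirconium (E)-alkenyl derivative of 21, Zr on the CH3-bearing alkene carbon, H on the carbon attached to C5, ring stereocentres as in 21 | CCC1=C[C@@H](C)[C@@H]2C(C)=C[C@](C)(/C=C(C)/[Zr](Cl)(C3C=CC=C3)C3C=CC=C3)[C@](C)(C(=O)OC)[C@@H]12 | intermediate
24 | methyl (1R,3aR,4R,5S,7aS)-3-ethyl-1,4,5,7-tetramethyl-5-[(1E,3E)-2-methyl-4-phenylbuta-1,3-dien-1-yl]-3a,4,5,7a-tetrahydro-1H-indene-4-carboxylate | CCC1=C[C@@H](C)[C@@H]2C(C)=C[C@](C)(/C=C(C)/C=C/c3ccccc3)[C@](C)(C(=O)OC)[C@@H]12 | intermediate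
25 | (1R,3aR,4R,5S,7aS)-3-ethyl-1,4,5,7-tetramethyl-5-[(1E,3E)-2-methyl-4-phenylbuta-1,3-dien-1-yl]-3a,4,5,7a-tetrahydro-1H-indene-4-carboxylic acid (Zyggomphic acid B) | CCC1=C[C@@H](C)[C@@H]2C(C)=C[C@](C)(/C=C(C)/C=C/c3ccccc3)[C@](C)(C(=O)O)[C@@H]12 | target

Total steps: 15. Longest linear sequence: 13 steps (steps 3 to 15, from 5); steps 1 and 2 form the short branch that delivers 4.

Steps most likely to fail

Step 10 (Proposed new method). The boron-to-rhodium transfer of the electron-poor, hindered dienylboronate may be slow, so that protodeboronation competes. The Michael closure onto the α-branched enoate, whose ester is likely twisted out of conjugation, may also be slow or poorly diastereoselective. The fallback uses known reactions only, sets out from 3 and comes back at 18; it makes the two bonds in separate operations and moves the conjugate alkenylation to an ester-free boronate. Alcohol 3 is silylated (TBSCl, imidazole) to silyl ether F1, which undergoes Miyaura borylation (B2pin2, PdCl2(dppf), KOPh) to boronate F2. Hayashi–Miyaura addition of F2 to 16 ([Rh(cod)Cl]2/BINAP, aq. KOH; ligand enantiomer chosen for the (S) adduct) should give silyloxy ketone F3. Desilylation (Bu4NF) gives hydroxy ketone F4 and MnO2 oxidation gives keto-enal F5. Aldol addition of the lithium enolate of 11 (LiN(iPr)2, −78 °C) to the aldehyde of F5 gives aldol F6. Mesylation and DBU elimination lead to 17, which is cyclised by intramolecular Michael addition under DBU or catalytic KOtBu to 18.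

Step 13. Facial control in the enolate methylation may be lost through attack on the equatorial face, and enolisation of the hindered ester may be incomplete. The fallback sets out from 19 and comes back at 21. Methylation (LiN(iPr)2, MeI) is carried out on the open-chain ester 19, where the enolate faces are differentiated by the adjacent cyclopentenyl stereocentre and not by the bicyclic ring. The C2-methylated ester F7 of the required configuration is separated from its epimer. Ring-closing metathesis under the conditions of step 12 then gives 21.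

Step 12. Catalyst loading at the neopentyl-type propenyl group may be slow and closure of a trisubstituted alkene next to a quaternary carbon reluctant, which leaves room for intermolecular metathesis or enyne metathesis at the alkyne. The fallback sets out from 18 and comes back at 20, replacing steps 11 and 12 and making no new compound. Ketone 18 is treated with stoichiometric Mo(=CHCMe2Ph)(=N-2,6-iPr2C6H3)[OCMe(CF3)2]2. Alkylidene exchange at the propenyl group is followed by intramolecular carbonyl olefination of the methyl ketone (alkylidene-mediated olefin metathesis/carbonyl olefination), which forms C6=C7 directly.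

Further compounds
F1 | step 10 | tert-butyl{[(2Z)-2-ethyl-3-iodoprop-2-en-1-yl]oxy}dimethylsilane | CC/C(=C/I)CO[Si](C)(C)C(C)(C)C
F2 | step 10 | tert-butyl{[(2Z)-2-ethyl-3-(4,4,5,5-tetramethyl-1,3,2-dioxaborolan-2-yl)prop-2-en-1-yl]oxy}dimethylsilane | CC/C(=C/B1OC(C)(C)C(C)(C)O1)CO[Si](C)(C)C(C)(C)C
F3 | step 10 | (4S,5Z)-7-[(tert-butyldimethylsilyl)oxy]-6-ethyl-4-methylhept-5-en-2-one | CC/C(=C/[C@@H](C)CC(C)=O)CO[Si](C)(C)C(C)(C)C
F4 | step 10 | (4S,5Z)-6-ethyl-7-hydroxy-4-methylhept-5-en-2-one | CC/C(=C/[C@@H](C)CC(C)=O)CO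
F5 | step 10 | (2Z,4S)-2-ethyl-4-methyl-6-oxohept-2-enal | CC/C(=C/[C@@H](C)CC(C)=O)C=O
F6 | step 10 | methyl (3S,4E)-2-[(2Z,4S)-2-ethyl-1-hydroxy-4-methyl-6-oxohept-2-en-1-yl]-3-methyl-3-(prop-1-yn-1-yl)hex-4-enoate | CC/C(=C/[C@@H](C)CC(C)=O)C(O)C(C(=O)OC)[C@@](C)(C#CC)/C=C/C
F7 | step 13 | methyl (2R,3R,4E)-2-[(1R,4R,5S)-2-ethyl-4-methyl-5-(prop-1-en-2-yl)cyclopent-2-en-1-yl]-2,3-dimethyl-3-(prop-1-yn-1-yl)hex-4-enoate | CCC1=C[C@@H](C)[C@H](C(C)=C)[C@H]1[C@@](C)(C(=O)OC)[C@@](C)(C#CC)/C=C/C
F0 | step 12 | none | none
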